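The plan rests on opening the 4-hydroxy-2-pyrone at its O1–C6 bond. Pyrone C5 and C6 are then the triple bond of (S)-pent-4-yn-2-ol, whose carbinol becomes the side-chain stereocentre, and C2–C4 with the C3 arylmethyl group form a tert-butyl β-keto ester. A cationic gold(I) catalyst lets the ester carbonyl oxygen add 6-endo to the alkyne terminus β to the ketone; this closes the pyrone ring and expels isobutene in one operation, leaving the stereocentre untouched. The precursor 14 is a tert-butyl 2-arylmethyl-3-oxooct-4-ynoate with a (7S)-silyloxy group and the 2-acetyl-3,4,5-trimethoxyphenyl ring, made by decarboxylative acylation of a benzylmalonate half-ester with a silyloxy ynoic acid.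

Key step: step 7

Remark: the carbinol is carried as its TBDPS ether, chosen over smaller silyl groups because it has to outlast AcOH in step 7 and BCl3 in step 8; compounds 1, 5 and 8 are assumed to be purchased.

Step 1
Reactants: 1 (S)-pent-4-yn-2-ol
Product: 2 (S)-tert-butyl(pent-4-yn-2-yloxy)diphenylsilane
Conditions: TBDPSCl (1.1 equiv), imidazole (2.2 equiv), DMF, 0 °C → rt
Reagents that add atoms: tert-butyl(chloro)diphenylsilane, CC(C)(C)[Si](Cl)(c1ccccc1)c1ccccc1
Why: Imidazole-promoted O-silylation of a secondary alcohol (silyl ether formation) is routine and leaves the C–O bond alone, so the (S) configuration is carried over unchanged.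

Step 2
Reactants: 2 (S)-tert-butyl(pent-4-yn-2-yloxy)diphenylsilane
Product: 4 (S)-5-[(tert-butyldiphenylsilyl)oxy]hex-2-ynoic acid, via lithium acetylide 3 (not isolated)
Conditions: n-BuLi (1.05 equiv), THF, −78 °C; CO2 (g), −78 → 0 °C; cold 1 M HCl to pH 3
Reagents that add atoms: carbon dioxide, O=C=O
Why: Deprotonation of the terminal alkyne and carboxylation of the lithium acetylide is the standard entry to 2-alkynoic acids, and the TBDPS ether tolerates n-BuLi at −78 °C and a brief cold acidification.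

Step 3
Reactants: 5 2-bromo-3,4,5-trimethoxybenzaldehyde
Product: 7 2-acetyl-3,4,5-trimethoxybenzaldehyde, via enol ether 6 (not isolated)
Conditions: tributyl(1-ethoxyvinyl)stannane (1.2 equiv), PdCl2(PPh3)2 (5 mol%), toluene, 100 °C; then 1 M HCl, THF, rt
Reagents that add atoms: tributyl(1-ethoxyvinyl)stannane, CCCC[Sn](CCCC)(CCCC)C(=C)OCC; water, O
Why: Migita–Kosugi–Stille coupling with the 1-ethoxyvinyl stannane as an acetyl anion equivalent is dependable for ortho-flanked aryl bromides (the ortho formyl group speeds oxidative addition), and dilute acid then hydrolyses the enol ether to the methyl ketone without harming the aldehyde.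

Step 4
Reactants: 7 2-acetyl-3,4,5-trimethoxybenzaldehyde; 8 Meldrum's acid
Product: 10 5-[(2-acetyl-3,4,5-trimethoxyphenyl)methyl]-2,2-dimethyl-1,3-dioxane-4,6-dione, via arylidene Meldrum's acid 9 (not isolated)
Conditions: Hantzsch ester (1.1 equiv), L-proline (10 mol%), EtOH, rt
Reagents that add atoms: none
Why: Knoevenagel condensation at the aldehyde (far more electrophilic than the hindered aryl ketone) followed by conjugate hydride transfer from the Hantzsch ester is the established three-component reductive alkylation of Meldrum's acid and should stop cleanly at mono-benzylation.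

Step 5
Reactants: 10 5-[(2-acetyl-3,4,5-trimethoxyphenyl)methyl]-2,2-dimethyl-1,3-dioxane-4,6-dione
Product: 11 2-[(2-acetyl-3,4,5-trimethoxyphenyl)methyl]-3-tert-butoxy-3-oxopropanoic acid (racemic)
Conditions: t-BuOH, reflux
Reagents that add atoms: tert-butanol, CC(C)(C)O
Why: Thermal alcoholysis of a 5-monosubstituted Meldrum's acid opens the dioxanedione with loss of acetone to give the malonic acid mono-tert-butyl ester, at a temperature below that at which the half-acid decarboxylates.

Step 6
Reactants: 4 (S)-5-[(tert-butyldiphenylsilyl)oxy]hex-2-ynoic acid; 11 2-[(2-acetyl-3,4,5-trimethoxyphenyl)methyl]-3-tert-butoxy-3-oxopropanoic acid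
Product: 14 tert-butyl (7S)-2-[(2-acetyl-3,4,5-trimethoxyphenyl)methyl]-7-[(tert-butyldiphenylsilyl)oxy]-3-oxooct-4-ynoate (C2 epimers), via acyl imidazole 12 (not isolated), via chloromagnesium half-ester salt 13 (not isolated)
Conditions: 4, CDI (1.0 equiv), THF, 0 °C → rt; then 11, MgCl2, Et3N, THF, rt; cold 0.5 M HCl work-up
Reagents that add atoms: none
Why: Magnesium-malonate decarboxylative Claisen acylation, in which the magnesium-chelated half-ester is C-acylated by the acyl imidazole and loses CO2 to give the β-keto ester directly; this soft enolisation leaves the aryl methyl ketone and the silyl ether alone, and the C2 epimer mixture does not matter because C2 becomes sp2 in step 7.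

Step 7
Reactants: 14 tert-butyl (7S)-2-[(2-acetyl-3,4,5-trimethoxyphenyl)methyl]-7-[(tert-butyldiphenylsilyl)oxy]-3-oxooct-4-ynoate
Product: 15 3-[(2-acetyl-3,4,5-trimethoxyphenyl)methyl]-6-[(2S)-2-[(tert-butyldiphenylsilyl)oxy]propyl]-4-hydroxy-2H-pyran-2-one
Conditions: (SPhos)AuNTf2 (5 mol%), MeNO2/AcOH (4:1), rt
Reagents that add atoms: none
Why: The cationic gold(I) centre coordinates the C4≡C5 triple bond of the ynone, the ester carbonyl oxygen adds anti to gold at C5, the resulting tert-butyl oxocarbenium ion loses isobutene, and protodeauration by AcOH releases the product as its 4-hydroxy-2-pyrone tautomer. The closest known reaction type is the gold(I)-catalysed cyclisation of tert-butyl 3-oxoalk-4-ynoates, 2-alkylated ones included, to 4-hydroxy-2-pyrones. The single ring is closed in the 6-endo-dig mode through the new O1–C6 bond. No stereocentre is created: C2 of 14 becomes the sp2 carbon C3 of the pyrone, and the (S)-carbinol, capped as a silyl ether, cannot take part. The step needs 6-endo O-attack to beat 5-exo O-attack at C4 and hydroarylation by the electron-rich arene; the ketone polarises the alkyne so that C5 is the electrophilic terminus, the 5-exo product would be a strained alkylidene furanone, and the arene could reach the alkyne only by an anti-Michael 6-exo or a 7-endo path. The tert-butyl group is what allows the oxocarbenium ion to collapse to the pyrone.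

Step 8
Reactants: 15 3-[(2-acetyl-3,4,5-trimethoxyphenyl)methyl]-6-[(2S)-2-[(tert-butyldiphenylsilyl)oxy]propyl]-4-hydroxy-2H-pyran-2-one
Product: 16 3-[(2-acetyl-3,4-dihydroxy-5-methoxyphenyl)methyl]-6-[(2S)-2-[(tert-butyldiphenylsilyl)oxy]propyl]-4-hydroxy-2H-pyran-2-one
Conditions: BCl3 (1 M in CH2Cl2, 5 equiv), CH2Cl2, −78 → 0 °C; ice-water
Reagents that add atoms: none
Why: Chelation-controlled aryl methyl ether cleavage, in which boron bound to the acetyl oxygen removes the ortho methyl group through a six-membered chelate and the resulting aryloxyboron chloride then reaches the adjacent central methoxy group to form a cyclic catechol borate, whereas the outer methoxy group next to the ring C–H has no such assistance and should remain, and the hindered TBDPS ether is the silyl ether least prone to Lewis-acid cleavage at or below 0 °C.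

Step 9
Reactants: 16 3-[(2-acetyl-3,4-dihydroxy-5-methoxyphenyl)methyl]-6-[(2S)-2-[(tert-butyldiphenylsilyl)oxy]propyl]-4-hydroxy-2H-pyran-2-one
Product: 17 Penicanesin D, 3-[(2-acetyl-3,4-dihydroxy-5-methoxyphenyl)methyl]-4-hydroxy-6-[(2S)-2-hydroxypropyl]-2H-pyran-2-one
Conditions: TBAF (6 equiv), THF, 0 °C → rt, Ar; 1 M HCl to pH 3
Reagents that add atoms: none
Why: Fluoride-mediated desilylation breaks only the O–Si bond, so the (S)-carbinol is released unchanged; the excess reagent allows for the acidic pyrone and phenol protons, and argon with an acidic work-up protects the catechol from oxidation.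

Compound list
1 | (S)-pent-4-yn-2-ol | C#CC[C@H](C)O | starting material
2 | (S)-tert-butyl(pent-4-yn-2-yloxy)diphenylsilane | C#CC[C@H](C)O[Si](c1ccccc1)(c1ccccc1)C(C)(C)C | intermediate
3 | lithium (S)-4-[(tert-butyldiphenylsilyl)oxy]pent-1-yn-1-ide (lithium acetylide) | [Li]C#CC[C@H](C)O[Si](c1ccccc1)(c1ccccc1)C(C)(C)C | intermediate
4 | (S)-5-[(tert-butyldiphenylsilyl)oxy]hex-2-ynoic acid | OC(=O)C#CC[C@H](C)O[Si](c1ccccc1)(c1ccccc1)C(C)(C)C | intermediate
5 | 2-bromo-3,4,5-trimethoxybenzaldehyde | COc1cc(C=O)c(Br)c(OC)c1OC | starting material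
6 | 2-(1-ethoxyvinyl)-3,4,5-trimethoxybenzaldehyde (enol ether) | CCOC(=C)c1c(C=O)cc(OC)c(OC)c1OC | intermediate
7 | 2-acetyl-3,4,5-trimethoxybenzaldehyde | CC(=O)c1c(C=O)cc(OC)c(OC)c1OC | intermediate
8 | Meldrum's acid (2,2-dimethyl-1,3-dioxane-4,6-dione) | CC1(C)OC(=O)CC(=O)O1 | starting material
9 | 5-[(2-acetyl-3,4,5-trimethoxyphenyl)methylidene]-2,2-dimethyl-1,3-dioxane-4,6-dione (arylidene Meldrum's acid) | CC(=O)c1c(C=C2C(=O)OC(C)(C)OC2=O)cc(OC)c(OC)c1OC | intermediate
10 | 5-[(2-acetyl-3,4,5-trimethoxyphenyl)methyl]-2,2-dimethyl-1,3-dioxane-4,6-dione | CC(=O)c1c(CC2C(=O)OC(C)(C)OC2=O)cc(OC)c(OC)c1OC | intermediate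
11 | 2-[(2-acetyl-3,4,5-trimethoxyphenyl)methyl]-3-tert-butoxy-3-oxopropanoic acid (racemic) | CC(=O)c1c(CC(C(=O)O)C(=O)OC(C)(C)C)cc(OC)c(OC)c1OC | intermediate
12 | (S)-5-[(tert-butyldiphenylsilyl)oxy]-1-(1H-imidazol-1-yl)hex-2-yn-1-one (acyl imidazole) | O=C(C#CC[C@H](C)O[Si](c1ccccc1)(c1ccccc1)C(C)(C)C)n1ccnc1 | intermediate
13 | chloromagnesium 2-[(2-acetyl-3,4,5-trimethoxyphenyl)methyl]-3-tert-butoxy-3-oxopropanoate (chloromagnesium half-ester salt) | [Mg+2].[Cl-].[O-]C(=O)C(Cc1cc(OC)c(OC)c(OC)c1C(C)=O)C(=O)OC(C)(C)C | intermediate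
14 | tert-butyl (7S)-2-[(2-acetyl-3,4,5-trimethoxyphenyl)methyl]-7-[(tert-butyldiphenylsilyl)oxy]-3-oxooct-4-ynoate (C2 epimers) | CC(C)(C)OC(=O)C(Cc1cc(OC)c(OC)c(OC)c1C(C)=O)C(=O)C#CC[C@H](C)O[Si](c1ccccc1)(c1ccccc1)C(C)(C)C | intermediate
15 | 3-[(2-acetyl-3,4,5-trimethoxyphenyl)methyl]-6-[(2S)-2-[(tert-butyldiphenylsilyl)oxy]propyl]-4-hydroxy-2H-pyran-2-one | COc1cc(Cc2c(O)cc(C[C@H](C)O[Si](c3ccccc3)(c3ccccc3)C(C)(C)C)oc2=O)c(C(C)=O)c(OC)c1OC | intermediate
16 | 3-[(2-acetyl-3,4-dihydroxy-5-methoxyphenyl)methyl]-6-[(2S)-2-[(tert-butyldiphenylsilyl)oxy]propyl]-4-hydroxy-2H-pyran-2-one | COc1cc(Cc2c(O)cc(C[C@H](C)O[Si](c3ccccc3)(c3ccccc3)C(C)(C)C)oc2=O)c(C(C)=O)c(O)c1O | intermediate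
17 | Penicanesin D, 3-[(2-acetyl-3,4-dihydroxy-5-methoxyphenyl)methyl]-4-hydroxy-6-[(2S)-2-hydroxypropyl]-2H-pyran-2-one | COc1cc(Cc2c(O)cc(C[C@H](C)O)oc2=O)c(C(C)=O)c(O)c1O | target

Total step count: 9. Longest linear sequence: 7 steps (5 → 7 → 10 → 11 → 14 → 15 → 16 → 17); the two-step alkyne branch (1 → 2 → 4) joins at step 6.

Steps most likely to fail

Step 6. Liberated imidazole may add in conjugate fashion to the ynoyl imidazole or to the ynone. C-acylation of the hindered α-arylmethyl malonate may be slow enough that plain protodecarboxylation takes over, and the product enolate may cyclise onto the alkyne under the basic conditions. The fallback attaches the arylmethyl group after ring closure instead. It sets out from 2: lithiation with n-BuLi and formylation with DMF should give (S)-5-[(tert-butyldiphenylsilyl)oxy]hex-2-ynal F1. Aldol addition of the lithium enolate of tert-butyl acetate (THF, −78 °C) should give tert-butyl (7S)-7-[(tert-butyldiphenylsilyl)oxy]-3-hydroxyoct-4-ynoate F2, and Dess–Martin oxidation should give tert-butyl (7S)-7-[(tert-butyldiphenylsilyl)oxy]-3-oxooct-4-ynoate F3. The gold(I) conditions of step 7 should convert this into 6-[(2S)-2-[(tert-butyldiphenylsilyl)oxy]propyl]-4-hydroxy-2H-pyran-2-one F4. Three-component reductive alkylation at pyrone C3 with aldehyde 7 and Hantzsch ester (L-proline, EtOH) then comes back to the route at 15.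

Step 8. Cleavage of the central methyl ether may stall after the ortho ether has gone, or the third ether may be attacked on longer exposure. The silyl ether may also be lost to the Lewis acid, after which the borylated secondary carbinol can ionise to a chloride with loss of configuration. The fallback carries the carbinol through the demethylation as an ester, which resists BCl3. It sets out from 15: TBAF should give 3-[(2-acetyl-3,4,5-trimethoxyphenyl)methyl]-4-hydroxy-6-[(2S)-2-hydroxypropyl]-2H-pyran-2-one F5. Ac2O in pyridine should give (2S)-1-[4-acetoxy-3-[(2-acetyl-3,4,5-trimethoxyphenyl)methyl]-2-oxo-2H-pyran-6-yl]propan-2-yl acetate F6. BCl3 as in step 8 with a methanol quench, which also removes the labile pyrone enol acetate, should give (2S)-1-[3-[(2-acetyl-3,4-dihydroxy-5-methoxyphenyl)methyl]-4-hydroxy-2-oxo-2H-pyran-6-yl]propan-2-yl acetate F7. Methanolysis with K2CO3 in MeOH under argon and acidification then comes back to the route at 17.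

Step 7. Closure may go 5-exo to the alkylidene furanone, the tert-butyl ester may be lost before cyclisation so that the β-keto acid decarboxylates, or the electron-rich arene may add to the activated alkyne. The fallback closes the ring by lactonisation at O1–C2 after hydrating the alkyne. It sets out from 14: conjugate addition of diethylamine (THF, rt) should give the vinylogous amide tert-butyl (7S)-2-[(2-acetyl-3,4,5-trimethoxyphenyl)methyl]-7-[(tert-butyldiphenylsilyl)oxy]-5-(diethylamino)-3-oxooct-4-enoate F8. Mild aqueous acid should hydrolyse it to tert-butyl (7S)-2-[(2-acetyl-3,4,5-trimethoxyphenyl)methyl]-7-[(tert-butyldiphenylsilyl)oxy]-3,5-dioxooctanoate F9. The classical β,δ-diketo ester lactonisation (TFA/TFAA, CH2Cl2, 0 °C → rt) then comes back to the route at 15.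

Further compounds
F1 | step 6 | (S)-5-[(tert-butyldiphenylsilyl)oxy]hex-2-ynal | O=CC#CC[C@H](C)O[Si](c1ccccc1)(c1ccccc1)C(C)(C)C
F2 | step 6 | tert-butyl (7S)-7-[(tert-butyldiphenylsilyl)oxy]-3-hydroxyoct-4-ynoate (C3 epimers) | CC(C)(C)OC(=O)CC(O)C#CC[C@H](C)O[Si](c1ccccc1)(c1ccccc1)C(C)(C)C
F3 | step 6 | tert-butyl (7S)-7-[(tert-butyldiphenylsilyl)oxy]-3-oxooct-4-ynoate | CC(C)(C)OC(=O)CC(=O)C#CC[C@H](C)O[Si](c1ccccc1)(c1ccccc1)C(C)(C)C
F4 | step 6 | 6-[(2S)-2-[(tert-butyldiphenylsilyl)oxy]propyl]-4-hydroxy-2H-pyran-2-one | O=c1cc(O)cc(C[C@H](C)O[Si](c2ccccc2)(c2ccccc2)C(C)(C)C)o1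
F5 | step 8 | 3-[(2-acetyl-3,4,5-trimethoxyphenyl)methyl]-4-hydroxy-6-[(2S)-2-hydroxypropyl]-2H-pyran-2-one | COc1cc(Cc2c(O)cc(C[C@H](C)O)oc2=O)c(C(C)=O)c(OC)c1OC
F6 | step 8 | (2S)-1-[4-acetoxy-3-[(2-acetyl-3,4,5-trimethoxyphenyl)methyl]-2-oxo-2H-pyran-6-yl]propan-2-yl acetate | COc1cc(Cc2c(OC(C)=O)cc(C[C@H](C)OC(C)=O)oc2=O)c(C(C)=O)c(OC)c1OC
F7 | step 8 | (2S)-1-[3-[(2-acetyl-3,4-dihydroxy-5-methoxyphenyl)methyl]-4-hydroxy-2-oxo-2H-pyran-6-yl]propan-2-yl acetate | COc1cc(Cc2c(O)cc(C[C@H](C)OC(C)=O)oc2=O)c(C(C)=O)c(O)c1O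
F8 | step 7 | tert-butyl (7S)-2-[(2-acetyl-3,4,5-trimethoxyphenyl)methyl]-7-[(tert-butyldiphenylsilyl)oxy]-5-(diethylamino)-3-oxooct-4-enoate | CCN(CC)C(C[C@H](C)O[Si](c1ccccc1)(c1ccccc1)C(C)(C)C)=CC(=O)C(Cc1cc(OC)c(OC)c(OC)c1C(C)=O)C(=O)OC(C)(C)C
F9 | step 7 | tert-butyl (7S)-2-[(2-acetyl-3,4,5-trimethoxyphenyl)methyl]-7-[(tert-butyldiphenylsilyl)oxy]-3,5-dioxooctanoate | CC(C)(C)OC(=O)C(Cc1cc(OC)c(OC)c(OC)c1C(C)=O)C(=O)CC(=O)C[C@H](C)O[Si](c1ccccc1)(c1ccccc1)C(C)(C)C
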